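**Retrosynthetic overview** (germacrane numbering: C1=C10, C4=C5, lactone O on C6, angelate on C8, OH on C2 and C9, C11–C13 the methylene-lactone unit)
1. Target 30 ← PMB ether 29 ← the ten-membered ring is closed last, at C1–C2, by an intramolecular Nozaki–Hiyama–Kishi coupling of seco iodo-aldehyde 27.
2. 27 ← angelate of alcohol 22, whose C7–C8 bond, C7/C8 stereocentres and α-methylene-γ-lactone come from a zinc Barbier allylation.
3. The Barbier partners are bromomethyl butenolide 11 (C2–C7, C11–C13) and α-PMB-oxy aldehyde 20 (C8–C10, C1 as a Z-vinyl iodide).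
4. 11 ← but-3-yn-1-ol (carboalumination, asymmetric vinylation, acrylate RCM); 20 ← (S)-glycerate acetonide (alkyne, anti-carbomagnesiation/iodination).
5. Ring order: butenolide (step 7) → transposed to the α-methylene lactone on coupling (step 14) → ten-membered carbocycle (step 18).

Assumption: the (−)-DAIB-catalysed vinyl transfer in step 4 is taken to follow the Si-face sense known for dialkylzinc additions.

**Step 1**
Reactants: 1 but-3-yn-1-ol
Product: 2 tert-butyl(but-3-yn-1-yloxy)dimethylsilane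
Conditions: TBSCl, imidazole, CH2Cl2, 0 °C to rt
Reagents that add atoms: tert-butyldimethylsilyl chloride, CC(C)(C)[Si](C)(C)Cl
Why: Silyl ether protection of the primary alcohol masks the future C2 oxygen through the organometallic steps.

**Step 2**
Reactants: 2 tert-butyl(but-3-yn-1-yloxy)dimethylsilane
Product: 4 (2E)-5-[(tert-butyldimethylsilyl)oxy]-3-methylpent-2-en-1-ol, via alkenyldimethylalane 3 (not isolated)
Conditions: Me3Al, Cp2ZrCl2 (0.25 equiv), CH2Cl2, 0 °C to rt; then n-BuLi, (CH2O)n, THF, −30 °C to rt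
Reagents that add atoms: trimethylaluminium, C[Al](C)C; formaldehyde (from paraformaldehyde), C=O
Why: Negishi zirconium-catalysed carboalumination adds Me and Al syn across the terminal alkyne, and hydroxymethylation of the alkenylalanate with retention fixes the E C4=C5 alkene.

**Step 3**
Reactants: 4 (2E)-5-[(tert-butyldimethylsilyl)oxy]-3-methylpent-2-en-1-ol
Product: 5 (2E)-5-[(tert-butyldimethylsilyl)oxy]-3-methylpent-2-enal
Conditions: MnO2, CH2Cl2, rt
Reagents that add atoms: none
Why: Chemoselective allylic oxidation gives the enal without E/Z scrambling.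

**Step 4**
Reactants: 5 (2E)-5-[(tert-butyldimethylsilyl)oxy]-3-methylpent-2-enal
Product: 6 (3S,4E)-7-[(tert-butyldimethylsilyl)oxy]-5-methylhepta-1,4-dien-3-ol
Conditions: (CH2=CH)2Zn, (−)-DAIB (8 mol %), toluene, −20 to 0 °C
Reagents that add atoms: divinylzinc, C=C[Zn]C=C
Why: Amino-alcohol-catalysed asymmetric alkenylzinc 1,2-addition, in which (−)-3-exo-(dimethylamino)isoborneol directs vinyl to the Si face of the enal and so sets the 3S carbinol (future C6).

**Step 5**
Reactants: 7 diethyl 2,2-bis(hydroxymethyl)malonate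
Product: 9 2-(bromomethyl)acrylic acid, via bis(hydroxymethyl)malonic acid 8 (not isolated)
Conditions: 48 % aq HBr, 85–90 °C, distil off volatiles
Reagents that add atoms: hydrogen bromide, Br
Why: Acid hydrolysis, decarboxylation, dehydration and OH-to-Br substitution in one pot give the acrylic acid from a cheap malonate.

**Step 6**
Reactants: 6 (3S,4E)-7-[(tert-butyldimethylsilyl)oxy]-5-methylhepta-1,4-dien-3-ol; 9 2-(bromomethyl)acrylic acid
Product: 10 (3S,4E)-7-[(tert-butyldimethylsilyl)oxy]-5-methylhepta-1,4-dien-3-yl 2-(bromomethyl)acrylate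
Conditions: DCC, DMAP (5 mol %), CH2Cl2, 0 °C
Reagents that add atoms: none
Why: Steglich esterification under near-neutral conditions acylates the bis-allylic alcohol without touching the stereocentre or the allylic bromide.

**Step 7**
Reactants: 10 (3S,4E)-7-[(tert-butyldimethylsilyl)oxy]-5-methylhepta-1,4-dien-3-yl 2-(bromomethyl)acrylate
Product: 11 (5R)-3-(bromomethyl)-5-[(1E)-4-[(tert-butyldimethylsilyl)oxy]-2-methylbut-1-en-1-yl]furan-2(5H)-one
Conditions: second-generation Grubbs catalyst RuCl2(=CHPh)(H2IMes)(PCy3) (5 mol %), toluene, 80 °C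
Reagents that add atoms: none
Why: Ring-closing metathesis between the vinyl group and the 1,1-disubstituted acrylate closes the five-membered butenolide, while the trisubstituted alkene cannot compete.

**Step 8**
Reactants: 12 methyl (4S)-2,2-dimethyl-1,3-dioxolane-4-carboxylate
Product: 14 (4R)-4-ethynyl-2,2-dimethyl-1,3-dioxolane, via (4S)-glyceraldehyde acetonide 13 (not isolated)
Conditions: i-Bu2AlH (1.05 equiv), CH2Cl2, −78 °C; then MeOH, K2CO3, dimethyl (1-diazo-2-oxopropyl)phosphonate, −78 °C to rt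
Reagents that add atoms: dimethyl (1-diazo-2-oxopropyl)phosphonate, CC(=O)C(=[N+]=[N-])P(=O)(OC)OC
Why: Partial ester reduction followed in the same flask by Ohira–Bestmann (Seyferth–Gilbert) homologation gives the alkyne without isolating the epimerisable aldehyde; the chiral-pool centre becomes C9.

**Step 9**
Reactants: 14 (4R)-4-ethynyl-2,2-dimethyl-1,3-dioxolane
Product: 15 (2R)-but-3-yne-1,2-diol
Conditions: Dowex 50W (H+ form), MeOH/H2O, rt
Reagents that add atoms: none
Why: Acid-catalysed acetonide hydrolysis frees the propargylic hydroxyl needed to direct the next step.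

**Step 10**
Reactants: 15 (2R)-but-3-yne-1,2-diol
Product: 17 (2R,3Z)-4-iodo-3-methylbut-3-ene-1,2-diol, via alkenylmagnesium bromide 16 (not isolated)
Conditions: MeMgBr (4 equiv), CuI (0.2 equiv), THF, −10 °C to rt; then I2, −78 to 0 °C
Reagents that add atoms: methylmagnesium bromide, C[Mg]Br; iodine, II
Why: Alkoxide-directed copper-catalysed anti-carbomagnesiation puts Me on the internal carbon and Mg on the terminus in a five-membered chelate, and iodinolysis with retention gives the Z-iodoalkene (C1=C10 geometry).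

**Step 11**
Reactants: 17 (2R,3Z)-4-iodo-3-methylbut-3-ene-1,2-diol
Product: 18 (4R)-4-[(1Z)-1-iodoprop-1-en-2-yl]-2-(4-methoxyphenyl)-1,3-dioxolane (both acetal epimers)
Conditions: 4-MeOC6H4CH(OMe)2, PPTS (cat.), CH2Cl2, rt
Reagents that add atoms: 4-methoxybenzaldehyde dimethyl acetal, COc1ccc(C(OC)OC)cc1
Why: Transacetalisation ties the 1,2-diol up as a p-methoxybenzylidene acetal ready for regioselective opening.

**Step 12**
Reactants: 18 (4R)-4-[(1Z)-1-iodoprop-1-en-2-yl]-2-(4-methoxyphenyl)-1,3-dioxolane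
Product: 19 (2R,3Z)-4-iodo-2-[(4-methoxybenzyl)oxy]-3-methylbut-3-en-1-ol
Conditions: i-Bu2AlH (3 equiv), CH2Cl2, −78 to 0 °C
Reagents that add atoms: none
Why: Reductive acetal opening, in which the aluminium binds the less hindered primary oxygen and cleaves that C–O bond, leaves the PMB ether on the secondary (C9) oxygen.

**Step 13**
Reactants: 19 (2R,3Z)-4-iodo-2-[(4-methoxybenzyl)oxy]-3-methylbut-3-en-1-ol
Product: 20 (2R,3Z)-4-iodo-2-[(4-methoxybenzyl)oxy]-3-methylbut-3-enal
Conditions: Dess–Martin periodinane, pyridine, CH2Cl2, 0 °C; used crude at once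
Reagents that add atoms: none
Why: Buffered Dess–Martin oxidation gives the α-alkoxy β,γ-unsaturated aldehyde without enolisation if it is not stored.

**Step 14**
Reactants: 11 (5R)-3-(bromomethyl)-5-[(1E)-4-[(tert-butyldimethylsilyl)oxy]-2-methylbut-1-en-1-yl]furan-2(5H)-one; 20 (2R,3Z)-4-iodo-2-[(4-methoxybenzyl)oxy]-3-methylbut-3-enal
Product: 22 (6R,7R,8R,9R)-1,2-seco-germacranolide alcohol: 12,6-olide with 11(13)-methylene, 8-OH, 9-OPMB, C2 as CH2OTBS, C1 as Z-vinyl iodide, via allylzinc bromide 21 (not isolated)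
Conditions: Zn dust, THF/sat. aq NH4Cl (2:1), 0 °C to rt
Reagents that add atoms: none
Why: Zinc Barbier allylation with allylic transposition: the butenolide β-carbon attacks anti to the C6 side chain (6,7-trans lactone), the ring-locked E-type allyl unit in a Zimmerman–Traxler chair gives the 7,8-anti adduct, and zinc chelation by the α-PMB ether of 20 is matched with this (8,9-syn).

**Step 15**
Reactants: 22 seco-germacranolide alcohol; 23 angelic acid, (2Z)-2-methylbut-2-enoic acid
Product: 25 (6R,7S,8R,9R)-8-angeloyloxy derivative of 22, via angelic trichlorobenzoic mixed anhydride 24 (not isolated)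
Conditions: 2,4,6-Cl3C6H2COCl, Et3N, toluene, rt, 2 h; then 22, toluene, 75 °C (no DMAP)
Reagents that add atoms: none
Why: Yamaguchi esterification through the preformed mixed anhydride acylates the only free hydroxyl (C8), and leaving out DMAP suppresses angelate-to-tiglate isomerisation.

**Step 16**
Reactants: 25 silyl ether angelate
Product: 26 (6R,7S,8R,9R)-primary alcohol: 25 with C2 as CH2OH
Conditions: HF·pyridine, pyridine, THF, 0 °C
Reagents that add atoms: none
Why: Buffered fluoride desilylation removes the primary TBS ether while the PMB ether, angelate and lactone stay intact.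

**Step 17**
Reactants: 26 primary alcohol
Product: 27 (6R,7S,8R,9R)-seco iodo-aldehyde: 26 with C2 as CHO
Conditions: Dess–Martin periodinane, pyridine, CH2Cl2, 0 °C; used at once
Reagents that add atoms: none
Why: Neutral Dess–Martin oxidation gives the β,γ-unsaturated aldehyde without migration of the C4=C5 alkene into conjugation.

**Step 18**
Reactants: 27 seco iodo-aldehyde
Product: 29 (2R,6R,7S,8R,9R)-8-angeloyloxy-2-hydroxy-9-[(4-methoxybenzyl)oxy]germacra-1(10)Z,4E,11(13)-trien-12,6-olide, via alkenylchromium dichloride 28 (not isolated)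
Conditions: CrCl2 (15 equiv), NiCl2 (0.2 equiv), DMSO/THF, 2 mM (slow addition), rt
Reagents that add atoms: none
Why: Nozaki–Hiyama–Kishi macrocyclization: oxidative addition of the Z-alkenyl iodide to zerovalent nickel, transmetalation to trivalent chromium and chemoselective addition to the aldehyde close the ten-membered ring with retention of the Z alkene; C2 is set by macrocyclic control, with 2R expected but not secure.

**Step 19**
Reactants: 29 macrocyclic PMB ether
Product: 30 (2R,6R,7S,8R,9R)-8-angeloyloxy-2,9-dihydroxygermacra-1(10)Z,4E,11(13)-trien-12,6-olide (target, CNP0280988.2)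
Conditions: DDQ (1.3 equiv), CH2Cl2/pH 7 buffer (10:1), 0 °C
Reagents that add atoms: none
Why: Oxidative PMB cleavage under buffered conditions frees the C9 hydroxyl without acyl migration or loss of the angelate.

**Compound list**
1 | but-3-yn-1-ol | C#CCCO | starting material
2 | tert-butyl(but-3-yn-1-yloxy)dimethylsilane | C#CCCO[Si](C)(C)C(C)(C)C | intermediate
3 | [(1E)-4-[(tert-butyldimethylsilyl)oxy]-2-methylbut-1-en-1-yl]dimethylalane | C[Al](C)/C=C(\C)CCO[Si](C)(C)C(C)(C)C | intermediate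
4 | (2E)-5-[(tert-butyldimethylsilyl)oxy]-3-methylpent-2-en-1-ol | OC/C=C(\C)CCO[Si](C)(C)C(C)(C)C | intermediate
5 | (2E)-5-[(tert-butyldimethylsilyl)oxy]-3-methylpent-2-enal | O=C/C=C(\C)CCO[Si](C)(C)C(C)(C)C | intermediate
6 | (3S,4E)-7-[(tert-butyldimethylsilyl)oxy]-5-methylhepta-1,4-dien-3-ol | CC(C)(C)[Si](C)(C)OCC/C(C)=C/[C@H](C=C)O | intermediate
7 | diethyl 2,2-bis(hydroxymethyl)malonate | CCOC(=O)C(CO)(CO)C(=O)OCC | starting material
8 | 2,2-bis(hydroxymethyl)malonic acid | OCC(CO)(C(=O)O)C(=O)O | intermediate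
9 | 2-(bromomethyl)acrylic acid | C=C(CBr)C(=O)O | intermediate
10 | (3S,4E)-7-[(tert-butyldimethylsilyl)oxy]-5-methylhepta-1,4-dien-3-yl 2-(bromomethyl)acrylate | CC(C)(C)[Si](C)(C)OCC/C(C)=C/[C@H](C=C)OC(=O)C(=C)CBr | intermediate
11 | (5R)-3-(bromomethyl)-5-[(1E)-4-[(tert-butyldimethylsilyl)oxy]-2-methylbut-1-en-1-yl]furan-2(5H)-one | CC(C)(C)[Si](C)(C)OCC/C(C)=C/[C@H]1OC(=O)C(CBr)=C1 | intermediate
12 | methyl (4S)-2,2-dimethyl-1,3-dioxolane-4-carboxylate | COC(=O)[C@@H]1COC(C)(C)O1 | starting material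
13 | (4S)-2,2-dimethyl-1,3-dioxolane-4-carbaldehyde | O=C[C@@H]1COC(C)(C)O1 | intermediate
14 | (4R)-4-ethynyl-2,2-dimethyl-1,3-dioxolane | C#C[C@@H]1COC(C)(C)O1 | intermediate
15 | (2R)-but-3-yne-1,2-diol | C#C[C@@H](O)CO | intermediate
16 | (1Z,3R)-3,4-bis(bromomagnesiooxy)-2-methylbut-1-en-1-ylmagnesium bromide | Br[Mg]/C=C(/C)[C@@H](O[Mg]Br)CO[Mg]Br | intermediate
17 | (2R,3Z)-4-iodo-3-methylbut-3-ene-1,2-diol | I/C=C(/C)[C@@H](O)CO | intermediate
18 | (4R)-4-[(1Z)-1-iodoprop-1-en-2-yl]-2-(4-methoxyphenyl)-1,3-dioxolane (acetal epimers) | I/C=C(/C)[C@@H]1COC(c2ccc(OC)cc2)O1 | intermediate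
19 | (2R,3Z)-4-iodo-2-[(4-methoxybenzyl)oxy]-3-methylbut-3-en-1-ol | I/C=C(/C)[C@@H](OCc1ccc(OC)cc1)CO | intermediate
20 | (2R,3Z)-4-iodo-2-[(4-methoxybenzyl)oxy]-3-methylbut-3-enal | I/C=C(/C)[C@@H](OCc1ccc(OC)cc1)C=O | intermediate
21 | {(5R)-5-[(1E)-4-[(tert-butyldimethylsilyl)oxy]-2-methylbut-1-en-1-yl]-2-oxo-2,5-dihydrofuran-3-yl}methylzinc bromide | CC(C)(C)[Si](C)(C)OCC/C(C)=C/[C@H]1OC(=O)C(C[Zn]Br)=C1 | intermediate
22 | (6R,7R,8R,9R)-1,2-seco-germacranolide: 12,6-olide, 11(13)-methylene, 8-OH, 9-OPMB, C2 CH2OTBS, C1 Z-vinyl iodide, 4E | CC(C)(C)[Si](C)(C)OCC/C(C)=C/[C@H]1OC(=O)C(=C)[C@@H]1[C@@H](O)[C@H](OCc2ccc(OC)cc2)/C(C)=C\I | intermediate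
23 | angelic acid, (2Z)-2-methylbut-2-enoic acid | C/C=C(/C)C(=O)O | starting material
24 | (2Z)-2-methylbut-2-enoic 2,4,6-trichlorobenzoic anhydride | C/C=C(/C)C(=O)OC(=O)c1c(Cl)cc(Cl)cc1Cl | intermediate
25 | (6R,7S,8R,9R)-8-angelate of 22 (C2 CH2OTBS) | CC(C)(C)[Si](C)(C)OCC/C(C)=C/[C@H]1OC(=O)C(=C)[C@@H]1[C@@H](OC(=O)/C(C)=C\C)[C@H](OCc2ccc(OC)cc2)/C(C)=C\I | intermediate
26 | (6R,7S,8R,9R)-8-angelate, C2 CH2OH | OCC/C(C)=C/[C@H]1OC(=O)C(=C)[C@@H]1[C@@H](OC(=O)/C(C)=C\C)[C@H](OCc2ccc(OC)cc2)/C(C)=C\I | intermediate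
27 | (6R,7S,8R,9R)-8-angelate, C2 CHO (seco iodo-aldehyde) | O=CC/C(C)=C/[C@H]1OC(=O)C(=C)[C@@H]1[C@@H](OC(=O)/C(C)=C\C)[C@H](OCc2ccc(OC)cc2)/C(C)=C\I | intermediate
28 | alkenylchromium dichloride of 27 (CrCl2 in place of I at C1) | O=CC/C(C)=C/[C@H]1OC(=O)C(=C)[C@@H]1[C@@H](OC(=O)/C(C)=C\C)[C@H](OCc2ccc(OC)cc2)/C(C)=C\[Cr](Cl)Cl | intermediate
29 | (2R,6R,7S,8R,9R)-8-angeloyloxy-2-hydroxy-9-[(4-methoxybenzyl)oxy]germacra-1(10)Z,4E,11(13)-trien-12,6-olide | C=C1C(=O)O[C@@H]2/C=C(\C)C[C@@H](O)/C=C(/C)[C@@H](OCc3ccc(OC)cc3)[C@H](OC(=O)/C(C)=C\C)[C@@H]12 | intermediate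
30 | (2R,6R,7S,8R,9R)-8-angeloyloxy-2,9-dihydroxygermacra-1(10)Z,4E,11(13)-trien-12,6-olide | C=C1C(=O)O[C@@H]2/C=C(\C)C[C@@H](O)/C=C(/C)[C@@H](O)[C@H](OC(=O)/C(C)=C\C)[C@@H]12 | target

**Totals**
Total step count: 19. Longest linear sequence: 12 steps (steps 1–4, 6, 7, 14–19; the branch through steps 8–13 and 14–19 is equally long).

**Steps most likely to fail, with fallbacks**

Step 18 is the weakest point. The ten-membered ring may close with the wrong or a mixed configuration at C2, because that centre rests on macrocyclic control alone. The fallback sets out from 27 and comes back at 29. The ring closure is run as before, and the crude C2 alcohols, containing the C2 epimer of 29 F1, are oxidised with Dess–Martin periodinane to the ten-membered dienone F2. This ketone is then reduced under reagent control with (S)-2-methyl-CBS-oxazaborolidine and catecholborane in toluene at −78 °C. The alkenyl side acts as the large group, so hydride is delivered to give the 2R alcohol 29.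

Step 14 is the second risk. Aldehyde 20 can enolise or isomerise in the aqueous zinc medium, and the C8 selectivity depends on chelation. The fallback sets out from 11 and comes back at 22. Bromide 11 is converted with bis(pinacolato)diboron and Pd2(dba)3 (cat.) in toluene at 50 °C into the pinacol allylboronate F3. F3 is combined with 20 under anhydrous, neutral conditions (toluene, rt, or Sc(OTf)3 cat. at −78 °C). This allylboration runs through the same closed chair, so the 6,7-trans/7,8-anti outcome is kept, and it gives the O-boryl adduct F4, which is hydrolysed on work-up to 22.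

Step 4 is the third risk. The enantioselectivity and facial sense of the catalytic vinyl transfer to this enal are not established. The fallback sets out from 5 and comes back at 6. Vinylmagnesium bromide in THF at −78 °C gives the racemic dienol F5. Sharpless kinetic resolution follows (Ti(Oi-Pr)4, D-(−)-diisopropyl tartrate, t-BuOOH 0.6 equiv, 4 Å sieves, CH2Cl2, −20 °C). It epoxidises the trisubstituted alkene of the 3R enantiomer, giving the erythro epoxy alcohol F6, and leaves the 3S dienol 6, which is separated by chromatography.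

**Further compounds**
F1 | step 18 | (2S,6R,7S,8R,9R)-8-angeloyloxy-2-hydroxy-9-[(4-methoxybenzyl)oxy]germacra-1(10)Z,4E,11(13)-trien-12,6-olide (C2 epimer of 29) | C=C1C(=O)O[C@@H]2/C=C(\C)C[C@H](O)/C=C(/C)[C@@H](OCc3ccc(OC)cc3)[C@H](OC(=O)/C(C)=C\C)[C@@H]12
F2 | step 18 | (6R,7S,8R,9R)-8-angeloyloxy-9-[(4-methoxybenzyl)oxy]-2-oxogermacra-1(10)Z,4E,11(13)-trien-12,6-olide | C=C1C(=O)O[C@@H]2/C=C(\C)CC(=O)/C=C(/C)[C@@H](OCc3ccc(OC)cc3)[C@H](OC(=O)/C(C)=C\C)[C@@H]12
F3 | step 14 | (5R)-5-[(1E)-4-[(tert-butyldimethylsilyl)oxy]-2-methylbut-1-en-1-yl]-3-[(4,4,5,5-tetramethyl-1,3,2-dioxaborolan-2-yl)methyl]furan-2(5H)-one | CC(C)(C)[Si](C)(C)OCC/C(C)=C/[C@H]1OC(=O)C(CB2OC(C)(C)C(C)(C)O2)=C1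
F4 | step 14 | 8-O-(pinacolatoboryl) derivative of 22 | CC(C)(C)[Si](C)(C)OCC/C(C)=C/[C@H]1OC(=O)C(=C)[C@@H]1[C@@H](OB2OC(C)(C)C(C)(C)O2)[C@H](OCc3ccc(OC)cc3)/C(C)=C\I
F5 | step 4 | racemic (4E)-7-[(tert-butyldimethylsilyl)oxy]-5-methylhepta-1,4-dien-3-ol | CC(C)(C)[Si](C)(C)OCC/C(C)=C/C(O)C=C
F6 | step 4 | erythro 4,5-epoxy alcohol from the 3R dienol: (1R)-1-{3-[2-(tert-butyldimethylsilyloxy)ethyl]-3-methyloxiran-2-yl}prop-2-en-1-ol | C=C[C@@H](O)[C@H]1O[C@]1(C)CCO[Si](C)(C)C(C)(C)C
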